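**Retrosynthetic overview**

1. The target is reached by global desilylation of bis-silyl ether 32, which is cut at C3′–C4′ (Negishi sp3–sp2 coupling) into alkylzinc 31 (fragment 1, ring A) and β-iodo enone 30 (fragment 2, arene). Numbering: ring A is the oxane O1, C2 (methyl and side chain), C3 (C=O), C4, C5 (CHOH), C6 (CMe2); the side chain runs from C1′ on C2 to the benzylic C10′.
2. Fragment 2: the E alkene C8′=C9′ comes from carboalumination of but-3-yn-1-ol and coupling with a benzylic chloride made by ortho-lithiation; the E iodoalkene C4′=C5′ comes from propynyl addition, hydrozirconation–iodination and oxidation.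
3. Fragment 1: the β-hydroxy ketone of ring A comes from enone 11 (conjugate borylation at C5, allylic oxidation at C3), which comes from dihydropyran 9 and ester 3. The ester carbon becomes C1′; Wittig olefination and two reductions add C2′ and C3′.
4. Key disconnection: ring A is cut at O1–C6 and C2–C3 into the ketone C=O of ethyl pyruvate and 4-methylpenta-1,3-diene (asymmetric hetero-Diels–Alder reaction). The enabling feature is that O1 lies between the quaternary C2 and the gem-dimethyl C6, so that C3–C4–C5–C6 is a diene unit whose C6 end stabilises charge and fixes the regiochemistry. The 3-oxo-5-hydroxy pattern maps onto a C4=C5 alkene with C3 as its only allylic CH, and the C2 side chain can begin as the chelating, activating ester.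
5. Ring formation: ring A is the only ring made (step 1); the arene is bought.

Key step: step 1

Remark: the sense of induction in step 1 is assigned by analogy with known additions to pyruvate esters under the same copper–bis(oxazoline) complex; if the diene approaches the other face, the enantiomeric ligand is used.

**Step 1**
Reactants: 1 ethyl pyruvate; 2 4-methylpenta-1,3-diene
Product: 3 ethyl (2S)-2,6,6-trimethyl-3,6-dihydro-2H-pyran-2-carboxylate
Conditions: CuCl2 (10 mol %), AgSbF6 (20 mol %), 2,2′-(propane-2,2-diyl)bis[(4S)-4-tert-butyl-4,5-dihydro-1,3-oxazole] (11 mol %), CH2Cl2, 25 °C, filter; then 1, 2 (3 equiv, freed of 2-methylpenta-1,3-diene), −20 → 25 °C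
Reagents that add atoms: none
Why: The α-keto ester 1 chelates the divalent copper–bis(oxazoline) Lewis acid through both carbonyl oxygens, and the unsubstituted terminus of diene 2 adds to the ketone carbon in a polar, strongly asynchronous [4+2] transition state whose positive charge sits on the gem-dimethyl terminus and is captured by the carbonyl oxygen, so that C2–C3 and O1–C6 form in one operation. The closest known reaction type is the copper–bis(oxazoline)-catalysed hetero-Diels–Alder reaction (and the related carbonyl-ene reaction) of pyruvate and glyoxylate esters with unactivated dienes and 1,1-disubstituted alkenes. Ring A closes by cycloaddition (in the stepwise limit, six-membered collapse of the copper alkoxide onto the tertiary end of the allyl cation). The only new stereocentre, C2, is set by the ligand: in the square-planar chelate the tert-butyl groups shield the Re face of the ketone, the diene attacks the Si face, and this should give 2S, the arrangement that becomes 2R of the target once the ester has become the side chain. The step needs regioselectivity (oxygen to the CMe2 end), which the two methyl groups secure by stabilising charge at C6 and blocking C–C bond formation there. It also needs ring closure to win over the ene pathway, which is helped because the reacting CH2= terminus has no allylic hydrogen on its own side.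

**Step 2**
Reactants: 3 ethyl (2S)-2,6,6-trimethyl-3,6-dihydro-2H-pyran-2-carboxylate; 4 ethyl (triphenyl-λ5-phosphanylidene)acetate
Product: 6 ethyl (2E)-3-[(2S)-2,6,6-trimethyl-3,6-dihydro-2H-pyran-2-yl]prop-2-enoate, via aldehyde 5 (not isolated)
Conditions: i-Bu2AlH (1.1 equiv), CH2Cl2, −78 °C; then 4, −78 → 25 °C
Reagents that add atoms: none
Why: Reduction of the hindered α-alkoxy ester should stop at the aluminium hemiacetal, which releases the non-enolisable aldehyde 5 on warming for in-situ Wittig olefination, so the ester carbon becomes C1′ and the quaternary C2 cannot epimerise.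

**Step 3**
Reactants: 6 ethyl (2E)-3-[(2S)-2,6,6-trimethyl-3,6-dihydro-2H-pyran-2-yl]prop-2-enoate
Product: 7 ethyl 3-[(2R)-2,6,6-trimethyl-3,6-dihydro-2H-pyran-2-yl]propanoate
Conditions: Cu(OAc)2·H2O (3 mol %), 1,2-bis(diphenylphosphino)benzene (3 mol %), (EtO)2MeSiH (2 equiv), t-BuOH (2 equiv), toluene, 25 °C
Reagents that add atoms: none
Why: Copper hydride conjugate reduction should touch only the electron-poor C1′=C2′ bond and leave the isolated ring alkene C4=C5, which is needed in step 6 (the descriptor at C2 changes by priority only).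

**Step 4**
Reactants: 7 ethyl 3-[(2R)-2,6,6-trimethyl-3,6-dihydro-2H-pyran-2-yl]propanoate
Product: 8 3-[(2R)-2,6,6-trimethyl-3,6-dihydro-2H-pyran-2-yl]propan-1-ol
Conditions: LiAlH4, THF, 0 °C
Reagents that add atoms: none
Why: Standard hydride reduction of the saturated ester to the primary alcohol; nothing else in 7 is reducible.

**Step 5**
Reactants: 8 3-[(2R)-2,6,6-trimethyl-3,6-dihydro-2H-pyran-2-yl]propan-1-ol
Product: 9 (2R)-2-(3-chloropropyl)-2,6,6-trimethyl-3,6-dihydro-2H-pyran
Conditions: PPh3, N-chlorosuccinimide, CH2Cl2, 0 → 25 °C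
Reagents that add atoms: N-chlorosuccinimide O=C1CCC(=O)N1Cl
Why: Appel-type chlorination of the unhindered primary alcohol gives a chloride that should be inert to the oxidation and borylation steps and is exchanged for iodide in step 9.

**Step 6**
Reactants: 9 (2R)-2-(3-chloropropyl)-2,6,6-trimethyl-3,6-dihydro-2H-pyran
Product: 11 (2R)-2-(3-chloropropyl)-2,6,6-trimethyl-2H-pyran-3(6H)-one, via allylic alcohol 10 (not isolated)
Conditions: SeO2 (0.5 equiv), t-BuOOH (3 equiv), CH2Cl2, 25 °C; then Dess–Martin periodinane, CH2Cl2, 25 °C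
Reagents that add atoms: tert-butyl hydroperoxide CC(C)(C)OO (source of the C3 oxygen); selenium dioxide O=[Se]=O (oxygen carrier)
Why: SeO2 allylic hydroxylation (ene reaction, then [2,3]-sigmatropic shift) returns oxygen to the carbon that loses hydrogen, and C3 is the only allylic CH in 9 because C2 and C6 are quaternary, so a single enone should result after Dess–Martin oxidation of the epimeric alcohols 10.

**Step 7**
Reactants: 11 (2R)-2-(3-chloropropyl)-2,6,6-trimethyl-2H-pyran-3(6H)-one
Product: 13 (2R,5R)-2-(3-chloropropyl)-5-hydroxy-2,6,6-trimethyloxan-3-one, via boronate 12 (not isolated)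
Conditions: CuCl (5 mol %), NaOtBu (10 mol %), 1-[2-(diphenylphosphino)ferrocenyl]ethyldicyclohexylphosphine (6 mol %, the enantiomer that delivers boron to the Re face of C5), B2pin2 (1.2 equiv), MeOH (2 equiv), THF, 0 → 25 °C; then NaBO3·4H2O, THF/H2O, 25 °C
Reagents that add atoms: sodium perborate [Na+].[Na+].O[B-]1(O)OO[B-](O)(O)OO1
Why: Copper-catalysed asymmetric conjugate borylation of the cyclic enone followed by stereoretentive C–B oxidation should give the β-hydroxy ketone; the chiral diphosphine, not the remote C2 centre, decides the face, and addition to the Re face of C5 gives 5R.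

**Step 8**
Reactants: 13 (2R,5R)-2-(3-chloropropyl)-5-hydroxy-2,6,6-trimethyloxan-3-one
Product: 14 (2R,5R)-2-(3-chloropropyl)-2,6,6-trimethyl-5-(triethylsilyloxy)oxan-3-one
Conditions: Et3SiOTf, 2,6-lutidine, CH2Cl2, −78 °C
Reagents that add atoms: triethylsilyl trifluoromethanesulfonate CC[Si](CC)(CC)OS(=O)(=O)C(F)(F)F
Why: Silyl triflate silylation protects the hindered secondary alcohol so that the organozinc reagent of step 18 is not protonated, and the weak base cannot trigger β-elimination.

**Step 9**
Reactants: 14 (2R,5R)-2-(3-chloropropyl)-2,6,6-trimethyl-5-(triethylsilyloxy)oxan-3-one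
Product: 15 (2R,5R)-2-(3-iodopropyl)-2,6,6-trimethyl-5-(triethylsilyloxy)oxan-3-one
Conditions: NaI (5 equiv), butan-2-one, 80 °C
Reagents that add atoms: sodium iodide [Na+].[I-]
Why: Finkelstein exchange under neutral conditions gives the primary iodide needed for zinc insertion without touching the ketone or the silyl ether.

**Step 10**
Reactants: 16 4-methoxy-3-methylphenol
Product: 17 (4-methoxy-3-methylphenoxy)tri(propan-2-yl)silane
Conditions: i-Pr3SiCl, imidazole, DMF, 25 °C
Reagents that add atoms: chlorotri(propan-2-yl)silane CC(C)[Si](Cl)(C(C)C)C(C)C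
Why: Silylation of the phenol installs a bulky group that should survive organolithium, organoaluminium and Grignard reagents and does not direct lithiation.

**Step 11**
Reactants: 17 (4-methoxy-3-methylphenoxy)tri(propan-2-yl)silane
Product: 20 {2-methoxy-3-methyl-5-[tri(propan-2-yl)silyloxy]phenyl}methanol, via aryllithium 18 (not isolated), via aldehyde 19 (not isolated)
Conditions: n-BuLi, TMEDA, Et2O, 0 → 25 °C; DMF, −78 → 0 °C; then MeOH, NaBH4, 0 °C
Reagents that add atoms: N,N-dimethylformamide CN(C)C=O
Why: Directed ortho-metalation: the methoxy group directs lithiation to its only free ortho position (the bulky silyloxy group is a poor director), and formylation followed by borohydride reduction of aldehyde 19 gives the benzylic alcohol.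

**Step 12**
Reactants: 20 {2-methoxy-3-methyl-5-[tri(propan-2-yl)silyloxy]phenyl}methanol
Product: 21 [3-(chloromethyl)-4-methoxy-5-methylphenoxy]tri(propan-2-yl)silane
Conditions: PPh3, N-chlorosuccinimide, CH2Cl2, 0 °C
Reagents that add atoms: N-chlorosuccinimide O=C1CCC(=O)N1Cl
Why: Appel-type chlorination of the benzylic alcohol under neutral conditions leaves the aryl silyl ether intact.

**Step 13**
Reactants: 21 [3-(chloromethyl)-4-methoxy-5-methylphenoxy]tri(propan-2-yl)silane; 22 but-3-yn-1-ol
Product: 24 (3E)-5-{2-methoxy-3-methyl-5-[tri(propan-2-yl)silyloxy]phenyl}-3-methylpent-3-en-1-ol, via alkenylalane 23 (not isolated)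
Conditions: 22, Me3Al (3 equiv), Cp2ZrCl2 (0.25 equiv), CH2Cl2, 0 → 25 °C; then 21, Pd(PPh3)4 (5 mol %), THF, 25 °C
Reagents that add atoms: trimethylaluminium C[Al](C)C
Why: Zirconium-catalysed syn-carboalumination places the methyl group on the internal alkyne carbon cis to aluminium, and palladium-catalysed coupling of alkenylalane 23 with the benzylic chloride proceeds with retention, fixing the E alkene C8′=C9′.

**Step 14**
Reactants: 24 (3E)-5-{2-methoxy-3-methyl-5-[tri(propan-2-yl)silyloxy]phenyl}-3-methylpent-3-en-1-ol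
Product: 25 (3E)-5-{2-methoxy-3-methyl-5-[tri(propan-2-yl)silyloxy]phenyl}-3-methylpent-3-enal
Conditions: Dess–Martin periodinane, NaHCO3, CH2Cl2, 0 °C
Reagents that add atoms: none
Why: Buffered Dess–Martin oxidation should give the β,γ-unsaturated aldehyde without moving the double bond into conjugation.

**Step 15**
Reactants: 25 (3E)-5-{2-methoxy-3-methyl-5-[tri(propan-2-yl)silyloxy]phenyl}-3-methylpent-3-enal; 26 prop-1-ynylmagnesium bromide
Product: 27 (6E)-8-{2-methoxy-3-methyl-5-[tri(propan-2-yl)silyloxy]phenyl}-6-methyloct-6-en-2-yn-4-ol (racemic at C4)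
Conditions: 26, THF, −78 °C
Reagents that add atoms: none
Why: 1,2-Addition of the alkynyl Grignard reagent at low temperature should outrun enolisation, and the new carbinol centre is of no consequence because it is oxidised in step 17.

**Step 16**
Reactants: 27 (6E)-8-{2-methoxy-3-methyl-5-[tri(propan-2-yl)silyloxy]phenyl}-6-methyloct-6-en-2-yn-4-ol
Product: 29 (2E,6E)-2-iodo-8-{2-methoxy-3-methyl-5-[tri(propan-2-yl)silyloxy]phenyl}-6-methylocta-2,6-dien-4-ol, via alkenylzirconocene 28 (not isolated)
Conditions: Cp2Zr(H)Cl (2.5 equiv), THF, 25 °C; then I2, 0 °C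
Reagents that add atoms: iodine II
Why: Hydrozirconation adds H and Zr syn across the alkyne with zirconium at the less hindered methyl-bearing carbon, and iodinolysis with retention should give the E iodoalkene with iodine trans to the carbinol; the trisubstituted alkene does not react.

**Step 17**
Reactants: 29 (2E,6E)-2-iodo-8-{2-methoxy-3-methyl-5-[tri(propan-2-yl)silyloxy]phenyl}-6-methylocta-2,6-dien-4-ol
Product: 30 (2E,6E)-2-iodo-8-{2-methoxy-3-methyl-5-[tri(propan-2-yl)silyloxy]phenyl}-6-methylocta-2,6-dien-4-one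
Conditions: Dess–Martin periodinane, NaHCO3, CH2Cl2, 0 °C
Reagents that add atoms: none
Why: Buffered Dess–Martin oxidation of the allylic alcohol should give the β-iodo enone while keeping the skipped C8′=C9′ bond out of conjugation.

**Step 18**
Reactants: 15 (2R,5R)-2-(3-iodopropyl)-2,6,6-trimethyl-5-(triethylsilyloxy)oxan-3-one; 30 (2E,6E)-2-iodo-8-{2-methoxy-3-methyl-5-[tri(propan-2-yl)silyloxy]phenyl}-6-methylocta-2,6-dien-4-one
Product: 32 (2R,5R)-2-[(4E,8E)-10-{2-methoxy-3-methyl-5-[tri(propan-2-yl)silyloxy]phenyl}-4,8-dimethyl-6-oxodeca-4,8-dien-1-yl]-2,6,6-trimethyl-5-(triethylsilyloxy)oxan-3-one, via alkylzinc iodide 31 (not isolated)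
Conditions: 15, Zn dust (activated with BrCH2CH2Br and Me3SiCl), LiCl, THF, 40 °C; then 30, PdCl2(dppf) (5 mol %), THF, 25 °C
Reagents that add atoms: none
Why: Zinc inserts into the primary C–I bond (ketone and silyl ether are tolerated), and Negishi sp3–sp2 coupling with the β-iodo enone proceeds with retention of alkene geometry, so the E bond C4′=C5′ and the whole carbon skeleton should form under neutral conditions.

**Step 19**
Reactants: 32 (2R,5R)-2-[(4E,8E)-10-{2-methoxy-3-methyl-5-[tri(propan-2-yl)silyloxy]phenyl}-4,8-dimethyl-6-oxodeca-4,8-dien-1-yl]-2,6,6-trimethyl-5-(triethylsilyloxy)oxan-3-one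
Product: 33 (2R,5R)-5-hydroxy-2-[(4E,8E)-10-(5-hydroxy-2-methoxy-3-methylphenyl)-4,8-dimethyl-6-oxodeca-4,8-dien-1-yl]-2,6,6-trimethyloxan-3-one
Conditions: HF·pyridine, pyridine, THF, 0 → 25 °C
Reagents that add atoms: none
Why: Buffered HF·pyridine should cleave both silyl ethers without base, so neither β-elimination of the C5 hydroxyl nor migration of the skipped alkene into conjugation is expected, and no stereocentre is touched.

**Compound list**

1 | ethyl 2-oxopropanoate (ethyl pyruvate) | CCOC(=O)C(C)=O | starting material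
2 | 4-methylpenta-1,3-diene | C=CC=C(C)C | starting material
3 | ethyl (2S)-2,6,6-trimethyl-3,6-dihydro-2H-pyran-2-carboxylate | CCOC(=O)[C@@]1(C)OC(C)(C)C=CC1 | intermediate
4 | ethyl (triphenyl-λ5-phosphanylidene)acetate | CCOC(=O)C=P(c1ccccc1)(c1ccccc1)c1ccccc1 | starting material
5 | (2S)-2,6,6-trimethyl-3,6-dihydro-2H-pyran-2-carbaldehyde | O=C[C@@]1(C)OC(C)(C)C=CC1 | intermediate
6 | ethyl (2E)-3-[(2S)-2,6,6-trimethyl-3,6-dihydro-2H-pyran-2-yl]prop-2-enoate | CCOC(=O)/C=C/[C@@]1(C)OC(C)(C)C=CC1 | intermediate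
7 | ethyl 3-[(2R)-2,6,6-trimethyl-3,6-dihydro-2H-pyran-2-yl]propanoate | CCOC(=O)CC[C@@]1(C)OC(C)(C)C=CC1 | intermediate
8 | 3-[(2R)-2,6,6-trimethyl-3,6-dihydro-2H-pyran-2-yl]propan-1-ol | OCCC[C@@]1(C)OC(C)(C)C=CC1 | intermediate
9 | (2R)-2-(3-chloropropyl)-2,6,6-trimethyl-3,6-dihydro-2H-pyran | ClCCC[C@@]1(C)OC(C)(C)C=CC1 | intermediate
10 | (2R,3RS)-2-(3-chloropropyl)-2,6,6-trimethyl-3,6-dihydro-2H-pyran-3-ol | ClCCC[C@@]1(C)OC(C)(C)C=CC1O | intermediate
11 | (2R)-2-(3-chloropropyl)-2,6,6-trimethyl-2H-pyran-3(6H)-one | ClCCC[C@@]1(C)OC(C)(C)C=CC1=O | intermediate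
12 | (2R,5R)-2-(3-chloropropyl)-2,6,6-trimethyl-5-(4,4,5,5-tetramethyl-1,3,2-dioxaborolan-2-yl)oxan-3-one | ClCCC[C@@]1(C)OC(C)(C)[C@H](B2OC(C)(C)C(C)(C)O2)CC1=O | intermediate
13 | (2R,5R)-2-(3-chloropropyl)-5-hydroxy-2,6,6-trimethyloxan-3-one | ClCCC[C@@]1(C)OC(C)(C)[C@H](O)CC1=O | intermediate
14 | (2R,5R)-2-(3-chloropropyl)-2,6,6-trimethyl-5-(triethylsilyloxy)oxan-3-one | ClCCC[C@@]1(C)OC(C)(C)[C@H](O[Si](CC)(CC)CC)CC1=O | intermediate
15 | (2R,5R)-2-(3-iodopropyl)-2,6,6-trimethyl-5-(triethylsilyloxy)oxan-3-one | ICCC[C@@]1(C)OC(C)(C)[C@H](O[Si](CC)(CC)CC)CC1=O | intermediate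
16 | 4-methoxy-3-methylphenol | COc1ccc(O)cc1C | starting material
17 | (4-methoxy-3-methylphenoxy)tri(propan-2-yl)silane | COc1ccc(O[Si](C(C)C)(C(C)C)C(C)C)cc1C | intermediate
18 | {2-methoxy-3-methyl-5-[tri(propan-2-yl)silyloxy]phenyl}lithium | COc1c(C)cc(O[Si](C(C)C)(C(C)C)C(C)C)cc1[Li] | intermediate
19 | 2-methoxy-3-methyl-5-[tri(propan-2-yl)silyloxy]benzaldehyde | COc1c(C)cc(O[Si](C(C)C)(C(C)C)C(C)C)cc1C=O | intermediate
20 | {2-methoxy-3-methyl-5-[tri(propan-2-yl)silyloxy]phenyl}methanol | COc1c(C)cc(O[Si](C(C)C)(C(C)C)C(C)C)cc1CO | intermediate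
21 | [3-(chloromethyl)-4-methoxy-5-methylphenoxy]tri(propan-2-yl)silane | COc1c(C)cc(O[Si](C(C)C)(C(C)C)C(C)C)cc1CCl | intermediate
22 | but-3-yn-1-ol | C#CCCO | starting material
23 | [(1E)-4-(dimethylalumanyloxy)-2-methylbut-1-en-1-yl]dimethylalumane | C[Al](C)/C=C(\C)CCO[Al](C)C | intermediate
24 | (3E)-5-{2-methoxy-3-methyl-5-[tri(propan-2-yl)silyloxy]phenyl}-3-methylpent-3-en-1-ol | COc1c(C)cc(O[Si](C(C)C)(C(C)C)C(C)C)cc1C/C=C(\C)CCO | intermediate
25 | (3E)-5-{2-methoxy-3-methyl-5-[tri(propan-2-yl)silyloxy]phenyl}-3-methylpent-3-enal | COc1c(C)cc(O[Si](C(C)C)(C(C)C)C(C)C)cc1C/C=C(\C)CC=O | intermediate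
26 | prop-1-ynylmagnesium bromide | CC#C[Mg]Br | starting material
27 | (6E)-8-{2-methoxy-3-methyl-5-[tri(propan-2-yl)silyloxy]phenyl}-6-methyloct-6-en-2-yn-4-ol (racemic at C4) | COc1c(C)cc(O[Si](C(C)C)(C(C)C)C(C)C)cc1C/C=C(\C)CC(O)C#CC | intermediate
28 | (E)-alkenylzirconocene chloride of 27 (Zr on the methyl-bearing alkene carbon, carbinol oxygen bound to a second Cp2ZrCl unit) | COc1c(C)cc(O[Si](C(C)C)(C(C)C)C(C)C)cc1C/C=C(\C)CC(O[Zr](Cl)(C1C=CC=C1)C1C=CC=C1)/C=C(\C)[Zr](Cl)(C1C=CC=C1)C1C=CC=C1 | intermediate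
29 | (2E,6E)-2-iodo-8-{2-methoxy-3-methyl-5-[tri(propan-2-yl)silyloxy]phenyl}-6-methylocta-2,6-dien-4-ol (racemic at C4) | COc1c(C)cc(O[Si](C(C)C)(C(C)C)C(C)C)cc1C/C=C(\C)CC(O)/C=C(\C)I | intermediate
30 | (2E,6E)-2-iodo-8-{2-methoxy-3-methyl-5-[tri(propan-2-yl)silyloxy]phenyl}-6-methylocta-2,6-dien-4-one | COc1c(C)cc(O[Si](C(C)C)(C(C)C)C(C)C)cc1C/C=C(\C)CC(=O)/C=C(\C)I | intermediate
31 | {3-[(2R,5R)-2,6,6-trimethyl-3-oxo-5-(triethylsilyloxy)oxan-2-yl]propyl}zinc iodide | I[Zn]CCC[C@@]1(C)OC(C)(C)[C@H](O[Si](CC)(CC)CC)CC1=O | intermediate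
32 | (2R,5R)-2-[(4E,8E)-10-{2-methoxy-3-methyl-5-[tri(propan-2-yl)silyloxy]phenyl}-4,8-dimethyl-6-oxodeca-4,8-dien-1-yl]-2,6,6-trimethyl-5-(triethylsilyloxy)oxan-3-one | COc1c(C)cc(O[Si](C(C)C)(C(C)C)C(C)C)cc1C/C=C(\C)CC(=O)/C=C(\C)CCC[C@@]1(C)OC(C)(C)[C@H](O[Si](CC)(CC)CC)CC1=O | intermediate
33 | (2R,5R)-5-hydroxy-2-[(4E,8E)-10-(5-hydroxy-2-methoxy-3-methylphenyl)-4,8-dimethyl-6-oxodeca-4,8-dien-1-yl]-2,6,6-trimethyloxan-3-one | COc1c(C)cc(O)cc1C/C=C(\C)CC(=O)/C=C(\C)CCC[C@@]1(C)OC(C)(C)[C@H](O)CC1=O | target

**Step count and risks**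

Total step count: 19. Longest linear sequence: 11 (steps 1–9, 18, 19).

Steps most likely to fail:

Step 1. The diene has a cis-methyl group at its substituted terminus and populates the cisoid conformer poorly, so the zwitterionic adduct may lose a proton (open-chain ene-type product) or the diene may oligomerise instead of closing ring A; facial selectivity may also be lower than with simpler partners. The fallback sets out from 1 and forms the same two bonds in separate, known operations. Mukaiyama aldol addition of the trimethylsilyl dienol ether of mesityl oxide, 4-methyl-2-(trimethylsilyloxy)penta-1,3-diene, to 1 under the same copper–bis(oxazoline) complex should give ethyl (2S)-2-hydroxy-2,6-dimethyl-4-oxohept-5-enoate F1 (C2–C3 bond and C2 stereocentre). Luche reduction (NaBH4, CeCl3·7H2O, MeOH, −40 °C) should give ethyl (2S,4RS)-2,4-dihydroxy-2,6-dimethylhept-5-enoate F2. Acid-catalysed cyclodehydration (camphorsulfonic acid, CH2Cl2) ionises the allylic alcohol, and the tertiary hydroxyl should capture the allyl cation at its gem-dimethyl end (O1–C6 bond), returning to the route at 3.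

Step 6. The ene reaction of SeO2 has to place selenium on the neopentyl-like alkene carbon C5, so the oxidation may be slow and give way to over-oxidation or decomposition. The fallback sets out from 9. Dye-sensitised photo-oxygenation (O2, tetraphenylporphyrin, light, CH2Cl2) should abstract the only allylic hydrogen, at C3, and give (6R)-6-(3-chloropropyl)-3-hydroperoxy-2,2,6-trimethyl-3,6-dihydro-2H-pyran F3, dehydrated with Ac2O/pyridine to the transposed enone (6R)-6-(3-chloropropyl)-2,2,6-trimethyl-2H-pyran-3(6H)-one F4. Weitz–Scheffer epoxidation (H2O2, NaOH, MeOH) should give (6R)-6-(3-chloropropyl)-4,5-epoxy-2,2,6-trimethyloxan-3-one F5. Wharton transposition (N2H4·H2O, AcOH, MeOH) moves the oxygen to C3 and returns to the route at allylic alcohol 10, which is oxidised to 11 as in the second stage of step 6.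

Step 7. Copper–boron addition at C5 next to the quaternary C6 may be sluggish, and the facial control by the ligand may be incomplete because the existing C2 centre gives no help. The fallback sets out from 11. Asymmetric Weitz–Scheffer epoxidation with H2O2 and a chiral primary-amine salt (9-amino-9-deoxy-epi-quinine bis(trifluoroacetate)) should give (2R,4S,5R)-2-(3-chloropropyl)-4,5-epoxy-2,6,6-trimethyloxan-3-one F6. Reductive cleavage of the Cα–O bond with SmI2 (THF/MeOH, −78 °C) leaves the C5–O bond untouched and returns to the route at 13.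

**Further compounds**

F1 | step 1 | ethyl (2S)-2-hydroxy-2,6-dimethyl-4-oxohept-5-enoate | CCOC(=O)[C@@](CC(=O)C=C(C)C)(C)O
F2 | step 1 | ethyl (2S,4RS)-2,4-dihydroxy-2,6-dimethylhept-5-enoate | CCOC(=O)[C@@](CC(O)C=C(C)C)(C)O
F3 | step 6 | (6R)-6-(3-chloropropyl)-3-hydroperoxy-2,2,6-trimethyl-3,6-dihydro-2H-pyran (C3 epimers) | ClCCC[C@@]1(C)OC(C)(C)C(OO)C=C1
F4 | step 6 | (6R)-6-(3-chloropropyl)-2,2,6-trimethyl-2H-pyran-3(6H)-one | ClCCC[C@@]1(C)OC(C)(C)C(=O)C=C1
F5 | step 6 | (6R)-6-(3-chloropropyl)-4,5-epoxy-2,2,6-trimethyloxan-3-one (epoxide epimers) | ClCCC[C@@]1(C)OC(C)(C)C(=O)C2OC12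
F6 | step 7 | (2R,4S,5R)-2-(3-chloropropyl)-4,5-epoxy-2,6,6-trimethyloxan-3-one | ClCCC[C@@]1(C)OC(C)(C)[C@@H]2O[C@@H]2C1=O
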